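The slowness with which gas enters solution is the first thing to reckon in this flask, and turning the constants into times at the charged amounts shows why.

substrate 1.9 M; gas phase 200 mM (held); free catalyst 4.0 mM; time 8.0 min

* amount of target at 8.0 min, in percent of the substrate charged
* concentration of dissolved gas in solution at 8.0 min, in percent of saturation

- where a step has two of a species, its rate is k times that concentration squared, and two are used at each turn
- at the start none of the gas is dissolved
- run time (flask): 8.0 min

    dissolved gas + target → over-reaction product (k1 = 1.01 /M/min)
    2 free catalyst → spent catalyst (k2 = 46.4 /M/min)
    substrate + dissolved gas + free catalyst → free catalyst + target (k3 = 15000 /M²/min)
    gas phase ⇌ dissolved gas, rate k4*(csat - [dissolved gas]) (k4 = 0.801 /min, csat = 200 mM)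

In this flask the uptake renews the solution on a time of 1.25 min, whereas the conversion to target, at the charged substrate and free catalyst, clears c(dissolved gas) in 0.00877 min, a far shorter time. The solution should therefore stay nearly empty, and the uptake, the rate-limiting step, should run at its full pace of 0.160 M/min. Dividing the charged substrate by that pace gives 11.9 min, the time the uptake needs to bring in one dissolved gas for each substrate charged, here called the filling time. The run covers 67.5% of that filling time, which is the first figure for y.

The weak link is the empty solution. Free catalyst has, by its step to spent catalyst, a first half-life of 2.69 min, shorter than the run, so by this reckoning about 1.01 mM remains at the end, beside about 0.618 M of substrate. Together they clear dissolved gas at 9.35 /min, still faster than k4, and balancing uptake against use puts the end of the run at 7.89% of saturation. Taking half of that as the average slackening of the uptake trims y to 64.8%, and this reckoning commits to those two figures.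

The forecast is lower on both, with 61.7% and 6.5%, and it starts from the same view: “The reaction is almost entirely limited by gas transfer”.

The simulation gives 61.2% and 6.25%.

By the end of the run in this flask the conversion has turned over 63.0% of the substrate charged, below the 67.5% that is the most the uptake can deliver by then into a solution kept empty. The slow uptake, together with the time allowed, is part of the reason target stands at 61.2%, since with the passage made instant it stands at 20.5%. With 0.76 M of substrate the filling time shrinks from 11.9 min to 4.74 min, well inside the run, and that neighbour flask ends with 0.25% of its substrate left, 76.2% as target and 23.5% as over-reaction product.

The rate constants belong to no real substance.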